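**Retrosynthetic overview**

- The target comes from a trans-fused hydroazulen-2-one (ring A: C1–C5; ring B: C1, C5–C10) by desilylation, aroylation of O6, hydroxyl-directed anti reduction of C2, acetylation and phenol release.
- Feature used: the methyl-bearing quaternary carbon C1 lies between C2 (carbonyl level) and C5 and belongs to both rings. It can therefore be inserted as one carbon into the C2–C5 bond of a four-membered ring C2–C3–C4–C5 by a diazo carbon tied to C5 through C6–C10, which forms ring A and ring B together.
- The cyclobutanone is kept as its 3,3-dichloro derivative, so that C5 and not C3 migrates. It comes from dichloroketene and a (Z)-silyl enol ether C4=C5 whose face is controlled by C6. The C1 sulfonylhydrazone is installed before the cycloaddition, while the C4 ketone is the only other carbonyl.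
- The acyclic chain comes from a Z-alkenyllithium at C8 (from but-2-yn-1-ol and 2-methyl-1,3-dithiane) and an (R)-epoxide (C6 from (R)-epichlorohydrin, C4 masked as 2-isopropyl-1,3-dithiane).
- Ring order: temporary four-membered ring (step 11), then ring A and ring B at once (step 12).

Key step: step 12

Assumption: the skeleton locants C1–C10 defined above are used for all intermediates (with them the target is 1R,2S,4R,5S,6S); Zn–Cu couple and 2-(trifluoromethyl)benzenesulfonohydrazide are taken as purchasable reagents; the face selectivity in step 11 and the C1 configuration in step 12 are predictions.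

**Route**

Step 1
Reactants: 1 but-2-yn-1-ol
Product: 3 (Z)-3-iodobut-2-en-1-ol, via cyclic sodium alkenylalanate 2 (not isolated)
Conditions: NaAlH2(OCH2CH2OCH3)2, THF, 0 °C → rt; then I2, −78 °C → rt
Reagents that add atoms: iodine, II
Why: Alkoxide-directed trans-hydroalumination of the propargylic alcohol places aluminium on C8 cis to the CH2O group, and iodinolysis with retention gives the Z-iodoalkene that later fixes C7 cis to C10.

Step 2
Reactants: 3 (Z)-3-iodobut-2-en-1-ol
Product: 4 (Z)-1-bromo-3-iodobut-2-ene
Conditions: CBr4, PPh3, CH2Cl2, 0 °C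
Reagents that add atoms: carbon tetrabromide, BrC(Br)(Br)Br
Why: Appel bromination converts the primary allylic alcohol into the bromide under neutral conditions without touching the alkenyl iodide or the alkene geometry.

Step 3
Reactants: 4 (Z)-1-bromo-3-iodobut-2-ene; 5 2-methyl-1,3-dithiane
Product: 7 2-[(Z)-3-iodobut-2-en-1-yl]-2-methyl-1,3-dithiane, via 2-lithio-2-methyl-1,3-dithiane 6 (not isolated)
Conditions: 5, n-BuLi, THF, −30 °C; then 4, −78 °C
Reagents that add atoms: none
Why: Corey–Seebach alkylation, in which the lithiated dithiane displaces the primary allylic bromide by SN2 and so joins C1 (with its methyl group, masked as a ketone) to C10, the alkenyl iodide being inert to the stabilised carbanion.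

Step 4
Reactants: 8 2-methylpropanal; 9 propane-1,3-dithiol
Product: 10 2-(propan-2-yl)-1,3-dithiane
Conditions: BF3·OEt2 (cat.), CH2Cl2, 0 °C → rt
Reagents that add atoms: none
Why: Lewis acid-catalysed dithioacetalisation of an unhindered aldehyde is a standard condensation and turns the future C4 carbonyl into an acyl anion equivalent.

Step 5
Reactants: 10 2-(propan-2-yl)-1,3-dithiane; 11 (R)-epichlorohydrin
Product: 14 2-[(2R)-oxiran-2-ylmethyl]-2-(propan-2-yl)-1,3-dithiane, via 2-lithio-2-(propan-2-yl)-1,3-dithiane 12 (not isolated), via lithium chlorohydrin alkoxide 13 (not isolated)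
Conditions: 10, t-BuLi, THF/HMPA 9:1, −78 °C; then 11, −78 → 0 °C
Reagents that add atoms: none
Why: Corey–Seebach reaction with an epoxide, in which the anion opens epichlorohydrin at the unsubstituted epoxide carbon and the alkoxide closes onto the chloromethyl group on warming, so that no bond at the stereocentre is touched and C6 is taken from the chiral pool (R in 14).

Step 6
Reactants: 7 2-[(Z)-3-iodobut-2-en-1-yl]-2-methyl-1,3-dithiane; 14 2-[(2R)-oxiran-2-ylmethyl]-2-(propan-2-yl)-1,3-dithiane
Product: 16 bis-dithiane alcohol, via Z-alkenyllithium 15 (not isolated)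
Conditions: 7, t-BuLi (2 equiv), Et2O, −78 °C; then 14, BF3·OEt2, −78 °C
Reagents that add atoms: none
Why: Iodine–lithium exchange keeps the alkene geometry and the BF3-activated terminal epoxide is opened at its CH2 carbon (C7) by the alkenyllithium, which forms C7–C8 and leaves the C6 stereocentre untouched (S in 16 by change of priorities only).

Step 7
Reactants: 16 bis-dithiane alcohol
Product: 17 bis-dithiane silyl ether
Conditions: t-BuMe2SiCl, imidazole, DMF, rt
Reagents that add atoms: tert-butyldimethylsilyl chloride, CC(C)(C)[Si](C)(C)Cl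
Why: Imidazole-promoted silylation of an unhindered secondary alcohol protects O6 for the enolisation, cycloaddition and ring-enlargement steps.

Step 8
Reactants: 17 bis-dithiane silyl ether
Product: 18 diketone
Conditions: PhI(OCOCF3)2 (3 equiv), NaHCO3, MeCN/H2O 9:1, 0 °C
Reagents that add atoms: water, O
Why: Oxidative dithioacetal hydrolysis with the hypervalent iodine reagent is fast at 0 °C and, buffered with bicarbonate, should unmask C4 and C1 in one operation without moving the C8=C9 double bond into conjugation or cleaving the silyl ether.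

Step 9
Reactants: 18 diketone
Product: 19 C1 sulfonylhydrazone
Conditions: 2-(CF3)C6H4SO2NHNH2 (1.0 equiv), THF, 0 °C → rt
Reagents that add atoms: 2-(trifluoromethyl)benzenesulfonohydrazide, NNS(=O)(=O)c1ccccc1C(F)(F)F
Why: Hydrazone condensation is much faster at the unhindered methyl ketone C1 than at the α-branched isopropyl ketone C4, so one equivalent of the hydrazide marks C1 alone as the diazo precursor at a stage where no cyclobutanone competes.

Step 10
Reactants: 19 C1 sulfonylhydrazone
Product: 21 (Z)-triethylsilyl enol ether, via dilithio species 20 (not isolated)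
Conditions: LiN(iPr)2 (2.1 equiv), THF, −78 °C; Et3SiCl, DMPU, −78 → −30 °C; aq. NaHCO3
Reagents that add atoms: chlorotriethylsilane, CC[Si](Cl)(CC)CC
Why: Kinetic enolisation and O-silylation, in which the first equivalent of base removes the acidic N–H (which also shields C1 and C10), the second deprotonates the C5 methylene and not the isopropyl methine, and the Z-enolate with the isopropyl group trans to the branched C6 substituent is favoured and trapped on oxygen (any N–Si bond is cleaved on aqueous work-up).

Step 11
Reactants: 21 (Z)-triethylsilyl enol ether; 22 trichloroacetyl chloride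
Product: 23 dichlorocyclobutanone sulfonylhydrazone
Conditions: Zn–Cu couple, Et2O/DME, slow addition of 22, 0 °C → rt
Reagents that add atoms: none
Why: Ketene–alkene [2+2] cycloaddition of dichloroketene with the electron-rich enol ether joins the ketene carbonyl carbon (C2) to nucleophilic C5 and CCl2 (C3) to C4 suprafacially, so the C4 silyloxy group and C6 become cis, and since A(1,3) strain holds H-6 in the enol ether plane the ketene should enter anti to the C6 silyloxy group, which sets C4 and C5 relative to C6.

Step 12
Reactants: 23 dichlorocyclobutanone sulfonylhydrazone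
Product: 27 trans-fused 3,3-dichlorohydroazulen-2-one, via sodium sulfonylhydrazonide 24 (not isolated), via diazoalkane 25 (not isolated), via diazonium betaine 26 (not isolated)
Conditions: NaH (1.0 equiv), THF, 0.005 M, −20 → 25 °C; no Lewis acid
Reagents that add atoms: none
Why: Proposed new method: deprotonation gives the sulfonylhydrazonide 24, which loses arenesulfinate at or below room temperature (Bamford–Stevens fragmentation) to the diazoalkane 25, whose nucleophilic carbon C1 adds to the strained, chlorine-activated carbonyl C2 to give the diazonium alkoxide 26, and C5, antiperiplanar to the leaving N2, shifts from C2 to C1 with retention at C5 and inversion at C1 (Tiffeneau–Demjanov-type 1,2-shift). The closest known reactions are the intermolecular diazoalkane homologation of 2,2-dichlorocyclobutanones to 2,2-dichlorocyclopentanones and the intramolecular Schmidt reaction of azidoalkyl ketones, but insertion of a tethered, fully substituted diazo carbon to give a fused bicycle has not been shown. Ring A (C1–C5) is closed by one-carbon enlargement of the four-membered ring, and ring B (C1, C5–C10) by contraction of the eight-membered ring of 26, itself formed by 8-exo-trig attack of C1 on C2. The new stereocentre C1 is controlled by the betaine: the tether brings C1 to the face of C2 that carries C6, and with N2 anti to C5 the small methyl group takes the crowded site between C3 and C5 while C10 points outward, which after inversion puts the methyl group trans to H-5 (trans ring fusion). The step needs migration of C5 and not of C3, and this is secured by the two chlorine atoms on C3, which suppress migration of that carbon and activate C2 so strongly that no Lewis acid, which would open the 3-silyloxycyclobutanone, is needed.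

Step 13
Reactants: 27 trans-fused 3,3-dichlorohydroazulen-2-one
Product: 28 trans-fused hydroazulen-2-one
Conditions: Zn dust, AcOH, TMEDA, EtOH, 0 °C → rt
Reagents that add atoms: none
Why: Zinc-mediated reductive dechlorination of an α,α-dichloro ketone runs through zinc enolates that acetic acid should protonate faster than the C4 silyloxy group can be expelled, and no stereocentre is affected.

Step 14
Reactants: 28 trans-fused hydroazulen-2-one
Product: 29 4,6-dihydroxy hydroazulen-2-one
Conditions: HF·pyridine, pyridine, THF, 0 °C → rt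
Reagents that add atoms: none
Why: Fluoride cleavage of both silyl ethers under pyridine buffering frees the tertiary C4 and secondary C6 hydroxyls without the base-induced retro-aldol opening that a basic fluoride source could cause in the β-hydroxy ketone.

Step 15
Reactants: 29 4,6-dihydroxy hydroazulen-2-one; 30 4-acetoxybenzoyl chloride
Product: 31 C6 4-acetoxybenzoate ketone
Conditions: 30 (1.5 equiv), pyridine, DMAP (cat.), CH2Cl2, 0 °C → rt
Reagents that add atoms: none
Why: DMAP-catalysed acylation distinguishes the secondary C6 hydroxyl from the tertiary, isopropyl-flanked C4 hydroxyl, so the protected 4-hydroxybenzoyl group should go on O6 only.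

Step 16
Reactants: 31 C6 4-acetoxybenzoate ketone
Product: 32 C2 alcohol
Conditions: Me4NBH(OAc)3, MeCN/AcOH 1:1, −20 °C
Reagents that add atoms: none
Why: Evans–Saksena reduction, in which the C4 hydroxyl exchanges onto boron and delivers hydride to the face of C2 that it occupies, should give the C2 alcohol trans (anti) to the C4 hydroxyl, that is 2S.

Step 17
Reactants: 32 C2 alcohol
Product: 33 C2 acetate
Conditions: Ac2O, pyridine, DMAP (cat.), CH2Cl2, 0 °C → rt
Reagents that add atoms: acetic anhydride, CC(=O)OC(C)=O
Why: DMAP-catalysed acetylation esterifies the only secondary hydroxyl (C2) and leaves the hindered tertiary C4 hydroxyl free.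

Step 18
Reactants: 33 C2 acetate
Product: 34 target CNP0275279.1
Conditions: NH4OAc, MeOH/H2O 4:1, rt
Reagents that add atoms: none
Why: Aryl acetates are far more electrophilic than alkyl acetates or alkyl benzoates, so buffered methanolysis with ammonium acetate should remove only the phenolic acetyl group and release the target.

**Compound list**

1 | but-2-yn-1-ol | CC#CCO | starting material
2 | cyclic sodium alkenylalanate: sodium 2,2-bis(2-methoxyethoxy)-3-methyl-2,5-dihydro-1,2-oxaluminol-2-uide (Al on C8 cis to CH2O; formed in situ) | C/C(=C/CO1)[Al-]1(OCCOC)OCCOC.[Na+] | intermediate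
3 | (Z)-3-iodobut-2-en-1-ol | C/C(I)=C/CO | intermediate
4 | (Z)-1-bromo-3-iodobut-2-ene | C/C(I)=C/CBr | intermediate
5 | 2-methyl-1,3-dithiane | CC1SCCCS1 | starting material
6 | 2-lithio-2-methyl-1,3-dithiane (formed in situ) | [Li]C1(C)SCCCS1 | intermediate
7 | 2-[(Z)-3-iodobut-2-en-1-yl]-2-methyl-1,3-dithiane | C/C(I)=C/CC1(C)SCCCS1 | intermediate
8 | 2-methylpropanal | CC(C)C=O | starting material
9 | propane-1,3-dithiol | SCCCS | starting material
10 | 2-(propan-2-yl)-1,3-dithiane | CC(C)C1SCCCS1 | intermediate
11 | (R)-epichlorohydrin | ClC[C@H]1CO1 | starting material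
12 | 2-lithio-2-(propan-2-yl)-1,3-dithiane (formed in situ) | [Li]C1(C(C)C)SCCCS1 | intermediate
13 | lithium chlorohydrin alkoxide: lithium (2R)-1-chloro-3-[2-(propan-2-yl)-1,3-dithian-2-yl]propan-2-olate (formed in situ) | CC(C)C1(SCCCS1)C[C@@H](O[Li])CCl | intermediate
14 | 2-[(2R)-oxiran-2-ylmethyl]-2-(propan-2-yl)-1,3-dithiane | CC(C)C1(SCCCS1)C[C@@H]2CO2 | intermediate
15 | Z-alkenyllithium: 2-[(E)-3-lithiobut-2-en-1-yl]-2-methyl-1,3-dithiane (formed in situ) | C/C([Li])=C/CC1(C)SCCCS1 | intermediate
16 | bis-dithiane alcohol: (2S,4Z)-4-methyl-6-(2-methyl-1,3-dithian-2-yl)-1-[2-(propan-2-yl)-1,3-dithian-2-yl]hex-4-en-2-ol | CC(C)C1(SCCCS1)C[C@@H](O)C/C(C)=C\CC2(C)SCCCS2 | intermediate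
17 | bis-dithiane silyl ether: tert-butyldimethylsilyl ether of 16 (6S; Z) | CC(C)C1(SCCCS1)C[C@@H](O[Si](C)(C)C(C)(C)C)C/C(C)=C\CC2(C)SCCCS2 | intermediate
18 | diketone: (4Z,7S)-7-[(tert-butyldimethylsilyl)oxy]-5,10-dimethylundec-4-ene-2,9-dione | CC(C)C(=O)C[C@@H](O[Si](C)(C)C(C)(C)C)C/C(C)=C\CC(C)=O | intermediate
19 | C1 sulfonylhydrazone: 2-(trifluoromethyl)benzenesulfonylhydrazone of 18 at the methyl ketone C1 (6S; Z) | CC(C)C(=O)C[C@@H](O[Si](C)(C)C(C)(C)C)C/C(C)=C\CC(C)=NNS(=O)(=O)c1ccccc1C(F)(F)F | intermediate
20 | dilithio species: N-lithio sulfonylhydrazonide and Z lithium enolate (C4=C5) of 19 (formed in situ) | CC(C)/C(O[Li])=C/[C@@H](O[Si](C)(C)C(C)(C)C)C/C(C)=C\CC(C)=NN([Li])S(=O)(=O)c1ccccc1C(F)(F)F | intermediate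
21 | (Z)-triethylsilyl enol ether of 19 (C4=C5; silyloxy group cis to C6; 6S) | CC(C)/C(O[Si](CC)(CC)CC)=C/[C@@H](O[Si](C)(C)C(C)(C)C)C/C(C)=C\CC(C)=NNS(=O)(=O)c1ccccc1C(F)(F)F | intermediate
22 | trichloroacetyl chloride | ClC(=O)C(Cl)(Cl)Cl | starting material
23 | dichlorocyclobutanone sulfonylhydrazone: ring C2(=O)–C3Cl2–C4(OSiEt3)(iPr)–C5H; C4–O cis to the C5 side chain; side chain C6(OTBS, S)–C7–C8(CH3)=C9 (Z)–C10–C1(=N–NH–SO2Ar)CH3 | O=C1C(Cl)(Cl)[C@@](O[Si](CC)(CC)CC)(C(C)C)[C@@H]1[C@@H](O[Si](C)(C)C(C)(C)C)C/C(C)=C\CC(C)=NNS(=O)(=O)c1ccccc1C(F)(F)F | intermediate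
24 | sodium sulfonylhydrazonide of 23 (formed in situ) | O=C1C(Cl)(Cl)[C@@](O[Si](CC)(CC)CC)(C(C)C)[C@@H]1[C@@H](O[Si](C)(C)C(C)(C)C)C/C(C)=C\CC(C)=N[N-]S(=O)(=O)c1ccccc1C(F)(F)F.[Na+] | intermediate
25 | diazoalkane: dichlorocyclobutanone of 23 with a 2-diazopropyl terminus at C1 (formed in situ) | O=C1C(Cl)(Cl)[C@@](O[Si](CC)(CC)CC)(C(C)C)[C@@H]1[C@@H](O[Si](C)(C)C(C)(C)C)C/C(C)=C\CC(C)=[N+]=[N-] | intermediate
26 | diazonium betaine: cis-fused bicyclo[6.2.0] alkoxide with the C1–C2 bond formed and N2+ on C1 (formed in situ) | [O-][C@@]12C(Cl)(Cl)[C@@](O[Si](CC)(CC)CC)(C(C)C)[C@@H]1[C@@H](O[Si](C)(C)C(C)(C)C)C/C(C)=C\C[C@@]2(C)[N+]#N | intermediate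
27 | trans-fused 3,3-dichlorohydroazulen-2-one: 4-OSiEt3, 4-isopropyl, 6-OTBS, 1-CH3, 8-CH3, C8=C9; H-5 trans to 1-CH3; configuration as in the target | O=C1C(Cl)(Cl)[C@@](O[Si](CC)(CC)CC)(C(C)C)[C@@H]2[C@@H](O[Si](C)(C)C(C)(C)C)CC(C)=CC[C@@]12C | intermediate
28 | trans-fused hydroazulen-2-one: 27 with C3H2 | O=C1C[C@@](O[Si](CC)(CC)CC)(C(C)C)[C@@H]2[C@@H](O[Si](C)(C)C(C)(C)C)CC(C)=CC[C@@]12C | intermediate
29 | 4,6-dihydroxy hydroazulen-2-one | O=C1C[C@@](O)(C(C)C)[C@@H]2[C@@H](O)CC(C)=CC[C@@]12C | intermediate
30 | 4-acetoxybenzoyl chloride | CC(=O)Oc1ccc(cc1)C(Cl)=O | starting material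
31 | C6 4-acetoxybenzoate ketone (4-OH free) | O=C1C[C@@](O)(C(C)C)[C@@H]2[C@@H](OC(=O)c3ccc(OC(C)=O)cc3)CC(C)=CC[C@@]12C | intermediate
32 | C2 alcohol (2S; 2-OH trans to 4-OH) | O[C@H]1C[C@@](O)(C(C)C)[C@@H]2[C@@H](OC(=O)c3ccc(OC(C)=O)cc3)CC(C)=CC[C@@]12C | intermediate
33 | C2 acetate with O-acetylated phenol | CC(=O)O[C@H]1C[C@@](O)(C(C)C)[C@@H]2[C@@H](OC(=O)c3ccc(OC(C)=O)cc3)CC(C)=CC[C@@]12C | intermediate
34 | CNP0275279.1: (1R,2S,4R,5S,6S)-2-acetoxy-4-hydroxy-4-isopropyl-1,8-dimethylbicyclo[5.3.0]dec-8-en-6-yl 4-hydroxybenzoate (skeleton locants) | CC(=O)O[C@H]1C[C@@](O)(C(C)C)[C@@H]2[C@@H](OC(=O)c3ccc(O)cc3)CC(C)=CC[C@@]12C | target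

**Step count and risks**

Total steps: 18. Longest linear sequence: 16 steps (steps 1–3 and 6–18).

Steps most likely to fail:

1. Step 12 (proposed new method). The diazoalkane may be consumed by 1,2-hydrogen shift, azine formation or cycloaddition onto the C8=C9 alkene before it reaches C2, or the betaine may collapse through its C1 epimer to the cis-fused ketone or a spiro-epoxide. The fallback builds rings A and B one after the other by known reactions and sets out from epoxide 14.
 - Copper-catalysed opening with isopropenylmagnesium bromide (CuI cat., THF) gives the homoallylic alcohol F1.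
 - Silylation gives the silyl ether F2, and dithiane hydrolysis gives the ketone F3.
 - Kinetic enolisation and silylation give the (Z)-enol ether F4, and dichloroketene cycloaddition gives the dichlorocyclobutanone F5.
 - Intermolecular ring enlargement with diazoethane, the known regioselective homologation of 2,2-dichlorocyclobutanones, gives the dichloro methylcyclopentanone F6 (both C1 epimers usable).
 - Zinc dechlorination gives the ketone F7.
 - The more substituted trimethylsilyl enol ether F8 (Me3SiCl, NaI, Et3N) is cleaved with MeLi, and the lithium enolate is allylated with allyl bromide anti to the C5 side chain to give the quaternary allyl methyl ketone F9.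
 - Ring-closing metathesis with the second-generation Grubbs catalyst between the C8 isopropenyl and C9 vinyl groups closes ring B and comes back to the route at 28, so step 13 is then not needed.

2. Step 11. The hindered enol ether may react slowly, so that dichloroketene acylates the sulfonylhydrazone N–H. The fallback takes the N–H out of play with a protecting group and sets out from 21: N-silylation (t-BuMe2SiOTf, Et3N, −78 °C) gives the N-silyl sulfonylhydrazone F10, the cycloaddition gives the N-silyl dichlorocyclobutanone F11, and brief treatment with aqueous acetic acid in THF cleaves the N–Si bond and comes back to the route at 23.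

3. Step 13. The zinc enolate formed after loss of the first chlorine may expel the C4 silyloxy group and give the cyclopentenone. The fallback sets out from 27 and replaces the two-electron zinc reduction by a radical chain hydrodechlorination (Bu3SnH, AIBN, toluene, 80 °C), a different reaction type in which C3 becomes a radical and never an enolate carbon; it comes back to the route at 28 and makes no new compound.

**Further compounds**

F1 | step 12 | (2S)-4-methyl-1-[2-(propan-2-yl)-1,3-dithian-2-yl]pent-4-en-2-ol | CC(C)C1(SCCCS1)C[C@@H](O)CC(C)=C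
F2 | step 12 | tert-butyldimethylsilyl ether of F1 | CC(C)C1(SCCCS1)C[C@@H](O[Si](C)(C)C(C)(C)C)CC(C)=C
F3 | step 12 | (5S)-5-[(tert-butyldimethylsilyl)oxy]-2,7-dimethyloct-7-en-3-one | CC(C)C(=O)C[C@@H](O[Si](C)(C)C(C)(C)C)CC(C)=C
F4 | step 12 | (Z)-triethylsilyl enol ether of F3 (C4=C5) | CC(C)/C(O[Si](CC)(CC)CC)=C/[C@@H](O[Si](C)(C)C(C)(C)C)CC(C)=C
F5 | step 12 | dichlorocyclobutanone from F4 (C4–O cis to the C5 side chain) | O=C1C(Cl)(Cl)[C@@](O[Si](CC)(CC)CC)(C(C)C)[C@@H]1[C@@H](O[Si](C)(C)C(C)(C)C)CC(C)=C
F6 | step 12 | 3,3-dichloro-1-methylcyclopentan-2-one from F5 (skeleton locants; C1 epimers) | O=C1C(Cl)(Cl)[C@@](O[Si](CC)(CC)CC)(C(C)C)[C@H]([C@@H](O[Si](C)(C)C(C)(C)C)CC(C)=C)C1C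
F7 | step 12 | dechlorinated 1-methylcyclopentan-2-one (C1 epimers) | O=C1C[C@@](O[Si](CC)(CC)CC)(C(C)C)[C@H]([C@@H](O[Si](C)(C)C(C)(C)C)CC(C)=C)C1C
F8 | step 12 | trimethylsilyl enol ether C1=C2 of F7 | C[Si](C)(C)OC1C[C@@](O[Si](CC)(CC)CC)(C(C)C)[C@H]([C@@H](O[Si](C)(C)C(C)(C)C)CC(C)=C)C=1C
F9 | step 12 | 1-allyl-1-methylcyclopentan-2-one (allyl trans to the C5 side chain) | O=C1C[C@@](O[Si](CC)(CC)CC)(C(C)C)[C@H]([C@@H](O[Si](C)(C)C(C)(C)C)CC(C)=C)[C@@]1(C)CC=C
F10 | step 11 | N-(tert-butyldimethylsilyl) derivative of 21 | CC(C)/C(O[Si](CC)(CC)CC)=C/[C@@H](O[Si](C)(C)C(C)(C)C)C/C(C)=C\CC(C)=NN([Si](C)(C)C(C)(C)C)S(=O)(=O)c1ccccc1C(F)(F)F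
F11 | step 11 | N-(tert-butyldimethylsilyl) derivative of 23 | O=C1C(Cl)(Cl)[C@@](O[Si](CC)(CC)CC)(C(C)C)[C@@H]1[C@@H](O[Si](C)(C)C(C)(C)C)C/C(C)=C\CC(C)=NN([Si](C)(C)C(C)(C)C)S(=O)(=O)c1ccccc1C(F)(F)F
F0 | step 13 | none | none
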